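## Structural features

The target is a tetracyclic ether of the asbestinin type. A cyclohexane and a tetrahydrofuran share the C1–C10 bond, a saturated oxonane (O, C2–C9) is fused to the tetrahydrofuran through C2 and C9, and an oxepane (C3–O–C16–C15–C14–C1–C2) ties the oxonane to the cyclohexane. It carries eleven stereocentres: the run C15–C14–C1–C2–C3, the run C9–C10–C11–C12, and the separate syn pair C6/C7. On the cyclohexane, C9 (on C10), the acetate (C11) and the methyl (C12) lie on one face, opposite to H1 and H10, and the C15 arm on C14 is trans to C2. The fragile points are the secondary acetate, C12 whenever C11 is a ketone (epimerisable, and the methyl is cis to the C10–C9 bond), and the tertiary C3–O ether under strong acid. The real difficulty is the nine-membered ring together with a stereocentre (C15) that has no neighbouring functional group to direct it. The key step uses the fact that C1 and C10 belong to both the tetrahydrofuran and the cyclohexane while C2–O–C9 is a three-atom bridge between them. One cycloaddition between an enone arm on C2 and a diene arm on C9 of a cis-2,9-disubstituted oxonane therefore closes both rings.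

## Logic of the disconnections

46 to 41. The acetyl C–O bond is cut first, then 45 is related through ketone 44 to its C11 epimer 43, and 43 to alkene 41 by removing O from C11 and H from C12. The trisubstituted C11=C12 bond is what the cycloaddition leaves behind; syn addition from the convex face sets C12 correctly but puts oxygen on the wrong face of C11, so one oxidation/reduction pair is accepted. Two stereocentres and the ester collapse to one alkene. The forward steps need convex-face attack on 41 and on 44, and no enolisation of 44 towards C12.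

41 to 39. The C16–O bond of the oxepane is cut, leaving a primary alcohol and the tertiary silyl ether on C3. The trans arrangement at C1/C14 already holds C16 close to the C3 oxygen, so the seven-membered ring can be closed last. The forward step needs displacement at a primary carbon by a hindered oxygen to outrun elimination.

39 to 36. C16 and the C15–H bond are removed, leading through 37 back to methyl ketone 36. This returns to the cycloadduct at the price of one new stereocentre (C15) created on a freely rotating isopropenyl group. The forward hydroboration must choose the isopropenyl group over the ring alkene and one face of it.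

36 to 35. C1–C10 and C13–C14 are cut in a retro-Diels–Alder sense. Two rings and three stereocentres (C1, C10, C14) disappear and a monocyclic oxonane with two unsaturated arms remains. The forward step needs exo and facial selectivity from the ring.

35 to 29. The C1=C14 bond, then C12=C13 and C10=C11, are cut as Wittig disconnections via 33 and 32; 30 serves twice. The arms reduce to two differentiated hydroxymethyl groups on C2 and C9. The diene must be finished before the C1 aldehyde is released, which requires a C1 protecting group that can be turned into the aldehyde in the presence of the diene and the tertiary silyl ether.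

29 to 26. C4–C5 is cut (as C4=C5) through 28 and 27. It is the only ring bond flanked by no stereocentre that an alkene would erase. The ring opens to an acyclic ether diene; closure must form a nine-membered ring next to the fully substituted C3.

26 to 24 and 25. The C3–C4 bond is cut. The tertiary carbinol becomes an α-alkoxy methyl ketone, so C3 can be set from C2 by chelation.

24 to 17 and 18. The C2–C3 bond is cut (through 23, 22 and 21) as an auxiliary-controlled glycolate aldol. This sets C2 independently of the remote C9; the C3 carbinol formed is oxidised away.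

17 to 11, 12 and 14. The O–C2 bond and the N-acyl bond are cut (through 13). The unsymmetrical secondary–secondary ether is reduced to a secondary alcohol plus a two-carbon acid; the alkylation must not disturb the neighbouring protected oxygen.

11 to 6. The C9–O bond is cut (through 9). C9 becomes the α-position of an aldehyde, so the oxygen can be introduced under catalyst control.

6 to 5. The C9–C10 bond is cut as a hydroformylation, which must be linear and must leave the internal alkene alone.

5 to 1 and 2. The O–CH3 bond and then C6–C7 are cut (through 4) as a crotylation, which must give the syn pair in one enantiomeric series.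

## Other disconnections considered

Alternative 1: The cut is O–C2, C1–C2 and C9–C10, so the tetrahydrofuran is built onto a preformed cyclohexadiene. In the forward sense dienyl diol A2 and enal A3 condense to an oxocarbenium ion at C2, C1 of the diene attacks it, and the allyl cation at C10 is quenched by migration of C9 to give A1 with a formyl group on C10.
- In its favour: it is convergent; the chair-like cationic cyclisation sets C1, C2, C9 and C10 together; C14, C15 and the C16 oxygen arrive with A2. C15 is therefore fixed before any ring exists, which is better than the chosen plan, where C15 rests on a late hydroboration.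
- Equal: A1 carries the same C11=C12 alkene with the C12 methyl, so the C11/C12 endgame is the same.
- Against it here: the angular formyl group has to be excised with retention; the oxonane must still be closed afterwards across the C5–C8 region, a medium-ring closure with no ether gauche effect to help; and C3 (tertiary ether), C6 (methoxy) and C7 (methyl) would have to be created on the finished ring under substrate control, whereas the chosen plan sets them on open chains with reagent control.
- Mechanism and step economy: a stepwise cationic cascade replaces a concerted cycloaddition, so more can divert (elimination, competing migration). The convergence is offset by the longer sequence after the key step.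

Alternative 2: The cut is C4–C5. In the forward sense the allyl vinyl ether in methylene dioxepane A5 rearranges [3,3], forming C4–C5 and breaking O–C7, to give the oxonenone A4 with a C3 ketone and a Z C6=C7 alkene.
- In its favour: the hydroisobenzofuran with all cyclohexane stereocentres, C11 oxygen and C15 included, is secured first, and the nine-membered ring arises by ring expansion without high dilution. On both points it is better than the chosen plan, which has a medium-ring metathesis and a late C15.
- Equal: the tetrahydrofuran stereochemistry is equally well defined in both plans.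
- Against it here: C3 must then be made from a ketone by methyl addition with the correct face (the oxygen has to point towards C16), and C6/C7 from the Z alkene by a regio- and face-selective hydration on a flexible ring. The chosen plan fixes C3, C6 and C7 before the ring is formed.
- Step economy: the synthesis of A5 (lactone formation, methylenation) is long, so the total is comparable or longer.

Alternative 3: The cut is C2–C3 and C8–C9. In the forward sense the oxyallyl cation generated from chloro ketone A7 adds across the 2- and 5-positions of furan A8 to give A6, in which the furan oxygen bridges C2 and C9 and the carbonyl carbon bridges C3 and C8.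
- In its favour: one step builds the oxonane/tetrahydrofuran half with C2, C3 and C9, from a seven-membered ketone that already holds C6/C7. For this half it is clearly more step-economical than the roughly eighteen steps of the chosen plan. The carbonyl bridge could hand its position to oxygen at C3 with retention by Baeyer–Villiger migration of the fully substituted carbon.
- Against it here: the extra carbon must then be removed from C8; the [4+3] step is stepwise and cationic, and its face and endo/exo sense for an unsymmetrical, tetrasubstituted cation are hard to predict; and the cyclohexane with C1, C10, C11, C12, C14 and C15 would have to be annulated onto the unactivated bridged C1=C10 alkene of A6, where no cycloaddition handle exists.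
- Comparison: the chosen plan is weaker on the first half and much stronger on the second.

Key step: step 19

Remark on the chemistry: C6 and C7 are syn along the C5–C8 chain, so the crotyl unit is delivered from the (Z)-crotylboronate; the E isomer would give the 6,7-anti series.
Remark on the chemistry: trienone 35 and cycloadduct 36 were checked centre by centre against the target (C2, C3, C6, C7, C9; in 36 also C1, C10, C14) and carry its spatial arrangement; no change was needed.
Remark on the chemistry: atoms of all intermediates carry the locants they have in the target; descriptors are the CIP descriptors of the compound named, so a descriptor can change where only a substituent changes. (S)-TRIP is taken as the antipode that directs attack to the Si face of the aldehyde.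

## Steps

Step 1
Reactants: 1 (Z)-crotylboronic acid pinacol ester; 2 (E)-but-2-enal
Product: 4 (3R,4R,5E)-3-methylhepta-1,5-dien-4-ol, via pinacol borate ester 3 (not isolated)
Conditions: (S)-TRIP phosphoric acid (5 mol%), 4 Å MS, toluene, −30 °C; aq. NaHCO3
Reagents that add atoms: none
Why: Chiral-phosphoric-acid-catalysed crotylboration through a closed chair transition state; the Z geometry of 1 becomes the syn C6/C7 relationship and the catalyst selects the Si face of the aldehyde, which fixes C6 and with it C7.

Step 2
Reactants: 4 (3R,4R,5E)-3-methylhepta-1,5-dien-4-ol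
Product: 5 (3R,4R,5E)-4-methoxy-3-methylhepta-1,5-diene
Conditions: NaH, MeI, THF, 0 °C → rt
Reagents that add atoms: iodomethane, CI
Why: Williamson etherification of the allylic alkoxide; at 0 °C methylation is faster than anionic oxy-Cope rearrangement and no stereocentre is touched.

Step 3
Reactants: 5 (3R,4R,5E)-4-methoxy-3-methylhepta-1,5-diene
Product: 6 (4R,5S,6E)-5-methoxy-4-methyloct-6-enal
Conditions: Rh(acac)(CO)2 (1 mol%), Xantphos (2 mol%), CO/H2 (1:1, 10 bar), toluene, 70 °C
Reagents that add atoms: carbon monoxide, [C-]#[O+]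
Why: Linear-selective hydroformylation of the terminal vinyl group adds C10; the wide-bite-angle ligand and the allylic methyl branch favour the linear aldehyde and the internal disubstituted alkene does not react under these conditions.

Step 4
Reactants: 6 (4R,5S,6E)-5-methoxy-4-methyloct-6-enal
Product: 9 (2S,4R,5S,6E)-5-methoxy-4-methyloct-6-ene-1,2-diol, via anilinooxy aldehyde 7 (not isolated), via anilinooxy alcohol 8 (not isolated)
Conditions: PhNO, D-proline (10 mol%), CHCl3, 4 °C; NaBH4, EtOH, 0 °C; Zn, AcOH, rt
Reagents that add atoms: nitrosobenzene, O=Nc1ccccc1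
Why: Proline-catalysed α-aminoxylation through the enamine, then reduction and N–O cleavage; D-proline sets C9 under catalyst control, the remote C6/C7 centres having little say.

Step 5
Reactants: 9 (2S,4R,5S,6E)-5-methoxy-4-methyloct-6-ene-1,2-diol
Product: 11 (2S,4R,5S,6E)-1-(benzyloxy)-5-methoxy-4-methyloct-6-en-2-ol, via dibutylstannylene acetal 10 (not isolated)
Conditions: Bu2SnO, toluene, reflux; BnBr, Bu4NI, 90 °C
Reagents that add atoms: benzyl bromide, BrCc1ccccc1
Why: Stannylene-mediated monoalkylation of a 1,2-diol goes to the primary oxygen; a benzyl ether is chosen because it cannot migrate in the next step and leaves in the later hydrogenation.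

Step 6
Reactants: 11 (2S,4R,5S,6E)-1-(benzyloxy)-5-methoxy-4-methyloct-6-en-2-ol; 12 bromoacetic acid
Product: 13 2-{[(2S,4R,5S,6E)-1-(benzyloxy)-5-methoxy-4-methyloct-6-en-2-yl]oxy}acetic acid
Conditions: NaH, THF–DMF, 0 °C → rt; 1 M HCl
Reagents that add atoms: none
Why: Williamson etherification of the secondary alkoxide with sodium bromoacetate forms the O–C2 bond; C9 is not involved in bond breaking.

Step 7
Reactants: 13 2-{[(2S,4R,5S,6E)-1-(benzyloxy)-5-methoxy-4-methyloct-6-en-2-yl]oxy}acetic acid; 14 (R)-4-benzyl-1,3-oxazolidin-2-one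
Product: 17 N-glycolyl oxazolidinone (C9 ether; 4R auxiliary), via mixed pivalic anhydride 15 (not isolated), via N-lithio oxazolidinone 16 (not isolated)
Conditions: PivCl, Et3N, THF, −78 → 0 °C; 14, n-BuLi, THF, −78 °C; combined, −78 → 0 °C
Reagents that add atoms: none
Why: N-Acylation through the mixed anhydride; the lithiated auxiliary attacks the unhindered alkoxyacetyl carbonyl and not the pivaloyl one.

Step 8
Reactants: 17 N-glycolyl oxazolidinone; 18 acetaldehyde
Product: 21 syn aldol adduct (2R,3S), via Z-dibutylboron enolate 19 (not isolated), via dibutylboron aldolate 20 (not isolated)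
Conditions: Bu2BOTf, Et3N, CH2Cl2, −78 → 0 °C; 18, −78 → 0 °C; pH 7 buffer, MeOH, H2O2, 0 °C
Reagents that add atoms: none
Why: Evans syn aldol through a Zimmerman–Traxler transition state; the (R)-benzyl auxiliary selects the enolate face and sets C2 in the arrangement the target needs, while the C3 carbinol centre is later oxidised away.

Step 9
Reactants: 21 syn aldol adduct
Product: 22 (2S,3S)-2-alkoxybutane-1,3-diol (C1 OH; C3 OH)
Conditions: LiBH4, MeOH (1 equiv), THF, 0 °C
Reagents that add atoms: none
Why: Reductive cleavage of the imide gives the C1 alcohol and returns the auxiliary; hydride reduction does not enolise C2.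

Step 10
Reactants: 22 (2S,3S)-2-alkoxybutane-1,3-diol
Product: 23 primary triethylsilyl ether (C1 OSiEt3; C3 OH)
Conditions: TESCl, imidazole, CH2Cl2, −78 → −20 °C
Reagents that add atoms: chlorotriethylsilane, CC[Si](Cl)(CC)CC
Why: Kinetic silylation of the primary hydroxyl; the silyl ether is non-chelating (needed in step 12) and is later converted directly into the C1 aldehyde.

Step 11
Reactants: 23 primary triethylsilyl ether
Product: 24 α-alkoxy methyl ketone (3S; C3 ketone)
Conditions: Dess–Martin periodinane, NaHCO3, CH2Cl2, 0 °C → rt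
Reagents that add atoms: none
Why: Buffered Dess–Martin oxidation of the secondary alcohol; neutral conditions keep the C2 centre next to the new ketone intact.

Step 12
Reactants: 24 α-alkoxy methyl ketone; 25 vinylmagnesium bromide
Product: 26 tertiary allylic alcohol (2S,3S; acyclic diene)
Conditions: CH2=CHMgBr, THF, −78 °C; aq. NH4Cl
Reagents that add atoms: none
Why: Cram-chelate addition: magnesium bridges the ketone oxygen and the C2 ether oxygen (the silyl ether on C1 does not chelate), and vinyl adds from the side of H2, which gives the 3S carbinol; adding vinyl to the methyl ketone, not methyl to a vinyl ketone, is the order that gives this epimer.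

Step 13
Reactants: 26 tertiary allylic alcohol
Product: 27 Z-oxonene alcohol (2S,3S,6S,7R,9S; C1 OSiEt3; C3 OH; C10 OBn)
Conditions: second-generation Grubbs catalyst RuCl2(=CHPh)(PCy3)(H2IMes) (10 mol%), CH2Cl2 (2 mM), 40 °C
Reagents that add atoms: none
Why: Ring-closing metathesis forms C4=C5 with loss of propene; the gauche preference of the two C–O bonds at the ether folds the chain, the free allylic hydroxyl keeps C3 small, and the nine-membered ring enforces the Z alkene.

Step 14
Reactants: 27 Z-oxonene alcohol
Product: 28 bis(triethylsilyl) oxonene (2S,3S,6S,7R,9S)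
Conditions: TESOTf, 2,6-lutidine, CH2Cl2, −78 → 0 °C
Reagents that add atoms: triethylsilyl trifluoromethanesulfonate, CC[Si](CC)(CC)OS(=O)(=O)C(F)(F)F
Why: Silylation of the tertiary alcohol with the silyl triflate; the bulky ether later biases the cycloaddition and serves as the oxygen nucleophile in step 22.

Step 15
Reactants: 28 bis(triethylsilyl) oxonene
Product: 29 saturated oxonane alcohol (2S,3S,6R,7R,9S; C10 OH)
Conditions: H2 (1 atm), 10% Pd/C, EtOAc, rt
Reagents that add atoms: none
Why: One hydrogenation saturates C4=C5 and cleaves the benzyl ether, freeing only the C10 hydroxyl; a neutral aprotic solvent keeps both silyl ethers.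

Step 16
Reactants: 29 saturated oxonane alcohol; 30 1-(triphenylphosphoranylidene)propan-2-one
Product: 32 C9 (E)-enone (2S,3S,6R,7R,9S), via C10 aldehyde 31 (not isolated)
Conditions: Dess–Martin periodinane, NaHCO3, CH2Cl2, 0 °C → rt; then 30, rt → 40 °C
Reagents that add atoms: none
Why: One-pot oxidation and Wittig reaction with a stabilised ylide gives the E C10=C11 bond; the α-alkoxy aldehyde is trapped before C9 can epimerise.

Step 17
Reactants: 32 C9 (E)-enone
Product: 33 C9 (E)-3-methylbuta-1,3-dienyl oxonane (2S,3S,6R,7R,9S)
Conditions: Ph3PCH3Br, KOtBu, THF, 0 °C; then 32, 0 °C → rt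
Reagents that add atoms: methyltriphenylphosphonium bromide, C[P+](c1ccccc1)(c1ccccc1)c1ccccc1.[Br-]
Why: Wittig methylenation of the enone carbonyl (1,2-addition) completes the diene with C12 methyl and C13 methylene; the E C10=C11 geometry from step 16 is retained.

Step 18
Reactants: 33 C9 dienyl oxonane; 30 1-(triphenylphosphoranylidene)propan-2-one
Product: 35 trienone (2S,3S,6R,7R,9S; E enone on C2; E diene on C9), via C1 aldehyde 34 (not isolated)
Conditions: (COCl)2, DMSO, CH2Cl2, −78 → −40 °C; Et3N, −78 → 0 °C; then 30, 0 °C → rt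
Reagents that add atoms: none
Why: Under Swern conditions a primary triethylsilyl ether is cleaved and oxidised directly to the aldehyde while the tertiary one survives; the stabilised ylide then gives the E enone, and any 35 that already cyclises in the flask is the product of step 19.

Step 19
Reactants: 35 trienone
Product: 36 tricyclic methyl ketone (1R,2S,3S,6R,7R,9S,10R,14R; C11=C12)
Conditions: toluene (5 mM), BHT (cat.), rt → 80 °C
Reagents that add atoms: none
Why: Thermal, concerted and asynchronous [4+2] cycloaddition of the C1=C14 enone to the C10=C11–C12=C13 diene; the closest known reaction type is the intramolecular Diels–Alder reaction of ether-tethered nona-1,3,8-trienes to cis-fused hexahydroisobenzofurans. The cyclohexene closes as the six-membered ring of the cycloaddition through C1–C10 and C13–C14; the tetrahydrofuran closes in the same event through C1–C10 alone, because C2–O–C9 already joins the diene terminus to the dienophile (fused mode, three-atom tether). C14 follows from the E geometry of the enone, transferred suprafacially, so the acetyl ends trans to C2. C1 and C10 are set together: the cis-2,9 arrangement holds both arms on one side of the oxonane and only the π faces turned away from C3 and C8 can meet, which puts H1 and H10 anti to H2 and H9. The cis ring fusion requires the acetyl exo; the endo mode would lead to a trans-fused bicycle that the nine-membered ring spans only with strain and would press the acetyl against the C3 silyl ether. The step therefore needs facial and exo selectivity, and both come from the ring (cis-2,9 substitution, allylic strain of H2 and H9 against the arms, bulk at C3), not from the dienophile substituent. Regiochemistry is fixed by the tether, and the ketone lowers the dienophile LUMO enough for reaction at or slightly above room temperature.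

Step 20
Reactants: 36 tricyclic methyl ketone
Product: 37 isopropenyl tricycle (1S,2S,3S,6R,7R,9S,10R,14R)
Conditions: Ph3PCH3Br, KOtBu, THF, 0 °C → rt
Reagents that add atoms: methyltriphenylphosphonium bromide, C[P+](c1ccccc1)(c1ccccc1)c1ccccc1.[Br-]
Why: Wittig methylenation adds C16; the acetyl is already trans to C2 (the stable arrangement), so the basic ylide has no driving force to epimerise C14.

Step 21
Reactants: 37 isopropenyl tricycle
Product: 39 primary alcohol (1S,2S,3S,6R,7R,9S,10R,14S,15R; C16 OH), via B-alkyl-9-BBN 38 (not isolated)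
Conditions: 9-BBN, THF, 0 °C → rt; NaOH, H2O2, 0 °C → rt
Reagents that add atoms: hydrogen peroxide, OO
Why: Hydroboration–oxidation; 9-BBN takes the 1,1-disubstituted alkene and leaves the trisubstituted ring alkene. C15 is set by 1,2-induction from C14: in the favoured staggered transition state H14 lies inside next to C16, the branched C1 is anti to the incoming borane and C13 is outside, which delivers hydrogen to the face that gives 15R.

Step 22
Reactants: 39 primary alcohol
Product: 41 tetracyclic alkene (1S,2S,3S,6R,7R,9S,10R,14S,15R; oxepane closed), via primary triflate 40 (not isolated)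
Conditions: Tf2O, 2,6-lutidine, CH2Cl2, −78 → 0 °C
Reagents that add atoms: none
Why: Intramolecular etherification: the triflate at C16 is displaced by the oxygen of the C3 silyl ether (7-exo-tet), and the silyloxonium ion loses the silyl group; the trans-diequatorial C1/C14 bonds hold the two ends close and no stereocentre is involved.

Step 23
Reactants: 41 tetracyclic alkene
Product: 43 11-epi alcohol (1S,2S,3S,6R,7R,9S,10S,11S,12R,14S,15R), via C11 alkylborane 42 (not isolated)
Conditions: BH3·THF, THF, 0 °C → rt; NaOH, H2O2
Reagents that add atoms: hydrogen peroxide, OO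
Why: Hydroboration–oxidation of the trisubstituted alkene places boron on C11 and hydrogen on C12, syn and from the convex face opposite the axial C10–C9 bond; this sets C12 (methyl cis to C9) and gives the C11 hydroxyl on the face that has to be inverted.

Step 24
Reactants: 43 11-epi alcohol
Product: 44 C11 ketone (1S,2S,3S,6R,7R,9S,10R,12R,14S,15R)
Conditions: Dess–Martin periodinane, pyridine, CH2Cl2, 0 °C
Reagents that add atoms: none
Why: Buffered, non-basic oxidation; the ketone is used at once, because C12 (axial methyl, cis to C9) could epimerise through the enol.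

Step 25
Reactants: 44 C11 ketone
Product: 45 C11 alcohol (1S,2S,3S,6R,7R,9S,10S,11R,12R,14S,15R)
Conditions: NaBH4, CeCl3·7H2O, MeOH, −40 °C
Reagents that add atoms: none
Why: Luche-type borohydride reduction; hydride arrives axially from the convex face because the opposite face is flanked by the axial C10–C9 bond and the axial C12 methyl, so the hydroxyl ends equatorial and cis to both, and the cold, weakly basic medium limits enolisation towards C12.

Step 26
Reactants: 45 C11 alcohol
Product: 46 CNP0289153.2 (1S,2S,3S,6R,7R,9S,10R,11R,12R,14S,15R)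
Conditions: Ac2O, DMAP (cat.), pyridine, CH2Cl2, rt
Reagents that add atoms: acetic anhydride, CC(=O)OC(C)=O
Why: DMAP-catalysed acylation of the equatorial secondary alcohol; nothing else in the molecule reacts and C11 is retained.

## Compound list

1 | (Z)-crotylboronic acid pinacol ester | C/C=C\CB1OC(C)(C)C(C)(C)O1 | starting material
2 | (E)-but-2-enal | C/C=C/C=O | starting material
3 | pinacol borate ester of 4 (O–B at C6; not isolated) | C/C=C/[C@@H](OB1OC(C)(C)C(C)(C)O1)[C@H](C)C=C | intermediate
4 | (3R,4R,5E)-3-methylhepta-1,5-dien-4-ol | C/C=C/[C@@H](O)[C@H](C)C=C | intermediate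
5 | (3R,4R,5E)-4-methoxy-3-methylhepta-1,5-diene | C/C=C/[C@@H](OC)[C@H](C)C=C | intermediate
6 | (4R,5S,6E)-5-methoxy-4-methyloct-6-enal | C/C=C/[C@@H](OC)[C@H](C)CCC=O | intermediate
7 | (2S,4R,5S,6E)-5-methoxy-4-methyl-2-(phenylaminooxy)oct-6-enal (not isolated) | C/C=C/[C@@H](OC)[C@H](C)C[C@H](ONc1ccccc1)C=O | intermediate
8 | (2S,4R,5S,6E)-5-methoxy-4-methyl-2-(phenylaminooxy)oct-6-en-1-ol (not isolated) | C/C=C/[C@@H](OC)[C@H](C)C[C@H](ONc1ccccc1)CO | intermediate
9 | (2S,4R,5S,6E)-5-methoxy-4-methyloct-6-ene-1,2-diol | C/C=C/[C@@H](OC)[C@H](C)C[C@H](O)CO | intermediate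
10 | dibutylstannylene acetal of 9 (2,2-dibutyl-1,3,2-dioxastannolane; not isolated) | C/C=C/[C@@H](OC)[C@H](C)C[C@H]1CO[Sn](CCCC)(CCCC)O1 | intermediate
11 | (2S,4R,5S,6E)-1-(benzyloxy)-5-methoxy-4-methyloct-6-en-2-ol | C/C=C/[C@@H](OC)[C@H](C)C[C@H](O)COCc1ccccc1 | intermediate
12 | bromoacetic acid | OC(=O)CBr | starting material
13 | 2-{[(2S,4R,5S,6E)-1-(benzyloxy)-5-methoxy-4-methyloct-6-en-2-yl]oxy}acetic acid | C/C=C/[C@@H](OC)[C@H](C)C[C@H](OCC(=O)O)COCc1ccccc1 | intermediate
14 | (R)-4-benzyl-1,3-oxazolidin-2-one | O=C1N[C@H](Cc2ccccc2)CO1 | starting material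
15 | mixed anhydride of 13 with pivalic acid (not isolated) | C/C=C/[C@@H](OC)[C@H](C)C[C@H](OCC(=O)OC(=O)C(C)(C)C)COCc1ccccc1 | intermediate
16 | lithium salt of 14 (N-lithio; not isolated) | [Li+].O=C1[N-][C@H](Cc2ccccc2)CO1 | intermediate
17 | (4R)-4-benzyl-3-(2-{[(2S,4R,5S,6E)-1-(benzyloxy)-5-methoxy-4-methyloct-6-en-2-yl]oxy}acetyl)-1,3-oxazolidin-2-one | C/C=C/[C@@H](OC)[C@H](C)C[C@H](OCC(=O)N1[C@H](Cc2ccccc2)COC1=O)COCc1ccccc1 | intermediate
18 | acetaldehyde | CC=O | starting material
19 | (Z)-dibutylboron enolate of 17 (not isolated) | C/C=C/[C@@H](OC)[C@H](C)C[C@H](O/C=C(\OB(CCCC)CCCC)N1[C@H](Cc2ccccc2)COC1=O)COCc1ccccc1 | intermediate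
20 | dibutylboron aldolate of 21 (not isolated) | C/C=C/[C@@H](OC)[C@H](C)C[C@H](O[C@H]([C@H](C)OB(CCCC)CCCC)C(=O)N1[C@H](Cc2ccccc2)COC1=O)COCc1ccccc1 | intermediate
21 | (4R)-4-benzyl-3-[(2R,3S)-3-hydroxy-2-{[(2S,4R,5S,6E)-1-(benzyloxy)-5-methoxy-4-methyloct-6-en-2-yl]oxy}butanoyl]-1,3-oxazolidin-2-one | C/C=C/[C@@H](OC)[C@H](C)C[C@H](O[C@H]([C@H](C)O)C(=O)N1[C@H](Cc2ccccc2)COC1=O)COCc1ccccc1 | intermediate
22 | (2S,3S)-2-{[(2S,4R,5S,6E)-1-(benzyloxy)-5-methoxy-4-methyloct-6-en-2-yl]oxy}butane-1,3-diol | C/C=C/[C@@H](OC)[C@H](C)C[C@H](O[C@@H](CO)[C@H](C)O)COCc1ccccc1 | intermediate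
23 | (2S,3S)-3-{[(2S,4R,5S,6E)-1-(benzyloxy)-5-methoxy-4-methyloct-6-en-2-yl]oxy}-4-[(triethylsilyl)oxy]butan-2-ol | C/C=C/[C@@H](OC)[C@H](C)C[C@H](O[C@@H](CO[Si](CC)(CC)CC)[C@H](C)O)COCc1ccccc1 | intermediate
24 | (3S)-3-{[(2S,4R,5S,6E)-1-(benzyloxy)-5-methoxy-4-methyloct-6-en-2-yl]oxy}-4-[(triethylsilyl)oxy]butan-2-one | C/C=C/[C@@H](OC)[C@H](C)C[C@H](O[C@@H](CO[Si](CC)(CC)CC)C(C)=O)COCc1ccccc1 | intermediate
25 | vinylmagnesium bromide | C=C[Mg]Br | starting material
26 | (3S,4S)-4-{[(2S,4R,5S,6E)-1-(benzyloxy)-5-methoxy-4-methyloct-6-en-2-yl]oxy}-3-methyl-5-[(triethylsilyl)oxy]pent-1-en-3-ol | C/C=C/[C@@H](OC)[C@H](C)C[C@H](O[C@@H](CO[Si](CC)(CC)CC)[C@@](C)(O)C=C)COCc1ccccc1 | intermediate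
27 | (2S,3S,6S,7R,9S)-oxon-4-ene (target locants; Z C4=C5) with C2 CH2OSiEt3, C3 CH3 and OH, C6 OCH3, C7 CH3, C9 CH2OBn | CO[C@@H]1/C=C\[C@](C)(O)[C@H](CO[Si](CC)(CC)CC)O[C@H](COCc2ccccc2)C[C@H]1C | intermediate
28 | (2S,3S,6S,7R,9S)-oxon-4-ene as 27 with C3 OSiEt3 | CO[C@@H]1/C=C\[C@](C)(O[Si](CC)(CC)CC)[C@H](CO[Si](CC)(CC)CC)O[C@H](COCc2ccccc2)C[C@H]1C | intermediate
29 | (2S,3S,6R,7R,9S)-oxonane with C2 CH2OSiEt3, C3 CH3 and OSiEt3, C6 OCH3, C7 CH3, C9 CH2OH | CO[C@@H]1CC[C@](C)(O[Si](CC)(CC)CC)[C@H](CO[Si](CC)(CC)CC)O[C@H](CO)C[C@H]1C | intermediate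
30 | 1-(triphenylphosphoranylidene)propan-2-one | CC(=O)C=P(c1ccccc1)(c1ccccc1)c1ccccc1 | starting material
31 | (2S,3S,6R,7R,9S)-oxonane as 29 with C9 CHO (not isolated) | CO[C@@H]1CC[C@](C)(O[Si](CC)(CC)CC)[C@H](CO[Si](CC)(CC)CC)O[C@H](C=O)C[C@H]1C | intermediate
32 | (2S,3S,6R,7R,9S)-oxonane as 29 with C9 (E)-3-oxobut-1-enyl | CO[C@@H]1CC[C@](C)(O[Si](CC)(CC)CC)[C@H](CO[Si](CC)(CC)CC)O[C@H](/C=C/C(C)=O)C[C@H]1C | intermediate
33 | (2S,3S,6R,7R,9S)-oxonane as 29 with C9 (E)-3-methylbuta-1,3-dienyl | CO[C@@H]1CC[C@](C)(O[Si](CC)(CC)CC)[C@H](CO[Si](CC)(CC)CC)O[C@H](/C=C/C(C)=C)C[C@H]1C | intermediate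
34 | (2R,3S,6R,7R,9S)-oxonane with C2 CHO, C3 CH3 and OSiEt3, C9 (E)-3-methylbuta-1,3-dienyl (not isolated) | CO[C@@H]1CC[C@](C)(O[Si](CC)(CC)CC)[C@H](C=O)O[C@H](/C=C/C(C)=C)C[C@H]1C | intermediate
35 | (2S,3S,6R,7R,9S)-trienone: oxonane with C2 (E)-3-oxobut-1-enyl, C3 CH3 and OSiEt3, C6 OCH3, C7 CH3, C9 (E)-3-methylbuta-1,3-dienyl | CO[C@@H]1CC[C@](C)(O[Si](CC)(CC)CC)[C@H](/C=C/C(C)=O)O[C@H](/C=C/C(C)=C)C[C@H]1C | intermediate
36 | (1R,2S,3S,6R,7R,9S,10R,14R)-tricyclic methyl ketone: cis-fused hexahydroisobenzofuran on the oxonane, C11=C12 with C12 CH3, C14 acetyl trans to C2, C3 OSiEt3 | CO[C@@H]1CC[C@](C)(O[Si](CC)(CC)CC)[C@H]2O[C@@H](C[C@H]1C)[C@@H]3C=C(C)C[C@@H](C(C)=O)[C@H]23 | intermediate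
37 | (1S,2S,3S,6R,7R,9S,10R,14R)-tricycle as 36 with C14 isopropenyl | CO[C@@H]1CC[C@](C)(O[Si](CC)(CC)CC)[C@H]2O[C@@H](C[C@H]1C)[C@@H]3C=C(C)C[C@@H](C(C)=C)[C@H]23 | intermediate
38 | B-alkyl-9-borabicyclo[3.3.1]nonane from 37 (boron on C16; C15 as in 39; not isolated) | CO[C@@H]1CC[C@](C)(O[Si](CC)(CC)CC)[C@H]2O[C@@H](C[C@H]1C)[C@@H]3C=C(C)C[C@@H]([C@@H](C)CB4C5CCCC4CCC5)[C@H]23 | intermediate
39 | (1S,2S,3S,6R,7R,9S,10R,14S,15R)-tricycle with C14 CH(CH3)CH2OH | CO[C@@H]1CC[C@](C)(O[Si](CC)(CC)CC)[C@H]2O[C@@H](C[C@H]1C)[C@@H]3C=C(C)C[C@@H]([C@@H](C)CO)[C@H]23 | intermediate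
40 | C16 trifluoromethanesulfonate of 39 (not isolated) | CO[C@@H]1CC[C@](C)(O[Si](CC)(CC)CC)[C@H]2O[C@@H](C[C@H]1C)[C@@H]3C=C(C)C[C@@H]([C@@H](C)COS(=O)(=O)C(F)(F)F)[C@H]23 | intermediate
41 | (1S,2S,3S,6R,7R,9S,10R,14S,15R)-tetracycle: oxepane C3–O–C16 closed, C11=C12 | CO[C@@H]1CC[C@]2(C)OC[C@H](C)[C@@H]3CC(C)=C[C@@H]4[C@H]3[C@@H]2O[C@H]4C[C@H]1C | intermediate
42 | C11 alkylborane from 41 (BH2 on C11, trans to the C12 methyl; not isolated) | CO[C@@H]1CC[C@]2(C)OC[C@H](C)[C@@H]3C[C@@H](C)[C@H](B)[C@@H]4[C@H]3[C@@H]2O[C@H]4C[C@H]1C | intermediate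
43 | (1S,2S,3S,6R,7R,9S,10S,11S,12R,14S,15R)-tetracyclic alcohol (C11 OH trans to C9 and to the C12 methyl) | CO[C@@H]1CC[C@]2(C)OC[C@H](C)[C@@H]3C[C@@H](C)[C@H](O)[C@@H]4[C@H]3[C@@H]2O[C@H]4C[C@H]1C | intermediate
44 | (1S,2S,3S,6R,7R,9S,10R,12R,14S,15R)-tetracyclic C11 ketone | CO[C@@H]1CC[C@]2(C)OC[C@H](C)[C@@H]3C[C@@H](C)C(=O)[C@@H]4[C@H]3[C@@H]2O[C@H]4C[C@H]1C | intermediate
45 | (1S,2S,3S,6R,7R,9S,10S,11R,12R,14S,15R)-tetracyclic alcohol (C11 OH cis to C9 and to the C12 methyl) | CO[C@@H]1CC[C@]2(C)OC[C@H](C)[C@@H]3C[C@@H](C)[C@@H](O)[C@@H]4[C@H]3[C@@H]2O[C@H]4C[C@H]1C | intermediate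
46 | CNP0289153.2, (1S,2S,3S,6R,7R,9S,10R,11R,12R,14S,15R)-11-acetate | CO[C@@H]1CC[C@]2(C)OC[C@H](C)[C@@H]3C[C@@H](C)[C@@H](OC(C)=O)[C@@H]4[C@H]3[C@@H]2O[C@H]4C[C@H]1C | target

## Step count and least certain steps

Total step count: 26. Longest linear sequence: 26 steps (fully linear from 1 and 2; 18 steps to trienone 35, the key step, 7 steps after it).

Step 19 (key step). The saturated nine-membered ring is more mobile than an unsaturated one, so facial or exo selectivity could erode, or the cycloaddition could become slow enough for the diene to polymerise. The fallback keeps the Z alkene of the ring through the cycloaddition and saturates it afterwards: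
- It sets out from 28. The benzyl ether is removed oxidatively (DDQ, CH2Cl2–buffer, visible light) to give the oxonene alcohol F1.
- One-pot Dess–Martin oxidation and Wittig reaction with 30 gives the oxonene enone F2, and methylenation (Ph3PCH3Br, KOtBu) gives the oxonene diene F3.
- Swern oxidation of the primary silyl ether and Wittig reaction with 30 give the oxonene trienone F4, which is heated in toluene to the unsaturated cycloadduct F5.
- Selective hydrogenation of the cis-disubstituted ring alkene of F5 in the presence of the trisubstituted C11=C12 bond (H2, RhCl(PPh3)3, benzene) comes back to the route at 36.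

Step 13. Cross-metathesis between chains at the propenyl end may outrun ring closure, because the last bond has to form on a vinyl group attached to the fully substituted C3. The fallback is a relay design that loads ruthenium on C4 first. It sets out from 24: chelation-controlled addition of (E)-hepta-1,6-dien-1-ylmagnesium bromide (THF, −78 °C) gives the relay alcohol F6. With the same catalyst, the terminal alkene of F6 is engaged, cyclopentene is expelled, and the carbene on C4 closes onto the unhindered propenyl group. This comes back to the route at 27.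

Step 21. The isopropenyl group rotates freely and C14 distinguishes its faces only through the size difference between C1 and C13, so the facial selectivity at C15 may be insufficient. The fallback sets C15 by catalyst-controlled hydrogenation:
- It sets out from 36. Kinetic enolisation at the methyl group and triflation (KN(SiMe3)2, PhNTf2, THF, −78 °C) give the enol triflate F7.
- Methoxycarbonylation (Pd(OAc)2, PPh3, CO, MeOH, Et3N, DMF) gives the acrylate F8, and hydrolysis (LiOH, THF–H2O) gives the acrylic acid F9.
- Carboxylate-directed asymmetric hydrogenation (H2, Ru(OAc)2[(R)-BINAP], MeOH), which leaves the ring alkene alone, gives the 15R acid F10.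
- Reduction with LiAlH4 (THF, 0 °C) comes back to the route at 39.

Step 22. The primary triflate may eliminate or be captured by triflate or lutidine before the hindered silyl ether oxygen closes the seven-membered ring. The fallback is a stepwise alkoxide etherification. It sets out from 39: Bu4NF (THF) gives the diol F11, selective sulfonylation of the primary hydroxyl (TsCl, Et3N, DMAP, CH2Cl2, 0 °C) gives the tosylate F12, and NaH in THF (0 → 50 °C) closes the oxepane through the tertiary alkoxide. This comes back to the route at 41.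

## Further compounds

F1 | step 19 | oxonene alcohol (Z C4=C5; C1 OSiEt3; C3 OSiEt3; C10 OH) | CO[C@@H]1/C=C\[C@](C)(O[Si](CC)(CC)CC)[C@H](CO[Si](CC)(CC)CC)O[C@H](CO)C[C@H]1C
F2 | step 19 | oxonene enone (C9 (E)-3-oxobut-1-enyl) | CO[C@@H]1/C=C\[C@](C)(O[Si](CC)(CC)CC)[C@H](CO[Si](CC)(CC)CC)O[C@H](/C=C/C(C)=O)C[C@H]1C
F3 | step 19 | oxonene diene (C9 (E)-3-methylbuta-1,3-dienyl) | CO[C@@H]1/C=C\[C@](C)(O[Si](CC)(CC)CC)[C@H](CO[Si](CC)(CC)CC)O[C@H](/C=C/C(C)=C)C[C@H]1C
F4 | step 19 | oxonene trienone (Z C4=C5; E enone on C2; E diene on C9) | CO[C@@H]1/C=C\[C@](C)(O[Si](CC)(CC)CC)[C@H](/C=C/C(C)=O)O[C@H](/C=C/C(C)=C)C[C@H]1C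
F5 | step 19 | unsaturated cycloadduct (as 36 with Z C4=C5) | CO[C@@H]1/C=C\[C@](C)(O[Si](CC)(CC)CC)[C@H]2O[C@@H](C[C@H]1C)[C@@H]3C=C(C)C[C@@H](C(C)=O)[C@H]23
F6 | step 13 | relay alcohol (as 26 with (E)-hepta-1,6-dien-1-yl on C3) | C/C=C/[C@@H](OC)[C@H](C)C[C@H](O[C@@H](CO[Si](CC)(CC)CC)[C@@](C)(O)/C=C/CCCC=C)COCc1ccccc1
F7 | step 21 | enol triflate of 36 (C15(OTf)=C16H2) | CO[C@@H]1CC[C@](C)(O[Si](CC)(CC)CC)[C@H]2O[C@@H](C[C@H]1C)[C@@H]3C=C(C)C[C@@H](C(=C)OS(=O)(=O)C(F)(F)F)[C@H]23
F8 | step 21 | methyl acrylate (C15 methylene; C16 CO2CH3) | CO[C@@H]1CC[C@](C)(O[Si](CC)(CC)CC)[C@H]2O[C@@H](C[C@H]1C)[C@@H]3C=C(C)C[C@@H](C(=C)C(=O)OC)[C@H]23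
F9 | step 21 | acrylic acid (C15 methylene; C16 CO2H) | CO[C@@H]1CC[C@](C)(O[Si](CC)(CC)CC)[C@H]2O[C@@H](C[C@H]1C)[C@@H]3C=C(C)C[C@@H](C(=C)C(=O)O)[C@H]23
F10 | step 21 | (15R)-propanoic acid (C15 CH3; C16 CO2H) | CO[C@@H]1CC[C@](C)(O[Si](CC)(CC)CC)[C@H]2O[C@@H](C[C@H]1C)[C@@H]3C=C(C)C[C@@H]([C@@H](C)C(=O)O)[C@H]23
F11 | step 22 | diol (C3 OH; C16 OH) | CO[C@@H]1CC[C@](C)(O)[C@H]2O[C@@H](C[C@H]1C)[C@@H]3C=C(C)C[C@@H]([C@@H](C)CO)[C@H]23
F12 | step 22 | C16 p-toluenesulfonate (C3 OH) | CO[C@@H]1CC[C@](C)(O)[C@H]2O[C@@H](C[C@H]1C)[C@@H]3C=C(C)C[C@@H]([C@@H](C)COS(=O)(=O)c4ccc(C)cc4)[C@H]23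
A1 | alternative 1 | C10-formyl hexahydroisobenzofuran | C[Si](C)(C)C#CC[C@@H]1O[C@H](/C(C)=C/CCO[Si](C(C)C)(C(C)C)C(C)C)[C@H]2[C@H]([C@@H](C)CO[Si](C(C)C)(C(C)C)C(C)C)CC(C)=C[C@@]12C=O
A2 | alternative 1 | dienyl diol (one carbinol epimer at the future formyl carbon, a centre lost in the shift) | C[Si](C)(C)C#CC[C@H](O)[C@@H](O)C1=C[C@H]([C@@H](C)CO[Si](C(C)C)(C(C)C)C(C)C)CC(C)=C1
A3 | alternative 1 | (E)-2-methyl-5-[(triisopropylsilyl)oxy]pent-2-enal | O=C/C(C)=C/CCO[Si](C(C)C)(C(C)C)C(C)C
A4 | alternative 2 | bridged oxonenone (C3 ketone; Z C6=C7) | C1/C(C)=C\CCC(=O)[C@H]2O[C@@H]1[C@H]3[C@@H]2[C@H]([C@@H](C)CO[Si](C)(C)C(C)(C)C)C[C@@H](C)[C@H]3O[Si](C)(C)C(C)(C)C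
A5 | alternative 2 | 2-methylene-1,4-dioxepane with methyl and vinyl on C7 (one C7 epimer, a centre lost in the rearrangement) | C1[C@@](C)(C=C)OC(=C)[C@H]2O[C@@H]1[C@H]3[C@@H]2[C@H]([C@@H](C)CO[Si](C)(C)C(C)(C)C)C[C@@H](C)[C@H]3O[Si](C)(C)C(C)(C)C
A6 | alternative 3 | oxygen- and carbonyl-bridged cyclodecene | CO[C@@H]1CC[C@]2(C)C(=O)[C@H]([C@H]1C)[C@@H]3O[C@H]2C=C3
A7 | alternative 3 | 2-chloro-5-methoxy-2,6-dimethylcycloheptanone (either epimer at the chlorinated carbon) | CO[C@@H]1CCC(C)(Cl)C(=O)C[C@H]1C
A8 | alternative 3 | furan | c1ccoc1
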